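**Retrosynthetic overview**
1. The target gibberellin (13-hydroxygibberell-16-ene-7,19,20-trioic acid) ⇐ its trimethyl ester; ring D is closed last by SmI2 ketyl–alkyne cyclisation (C13–C16) of an ABC keto alkyne.
2. Key step: ring B and the C8 quaternary centre come from 5-exo cyclisation of a C6 α-ester radical onto the C8=C14 alkene of ring C (C6–C8 bond).
3. C9–C10 comes from a reductive Ireland–Claisen rearrangement of a ring A enoate esterified to a ring C allylic alcohol; the ester is made by carbonylative coupling.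
4. Ring A: Robinson annulation (C4), CBS reduction, Johnson–Claisen (C5–C6). Ring C: cyclohexane-1,2-dione monoketal, propargylation, dehydrogenation, CBS reduction.
5. Ring order: A and C separately, then B (radical), then D.

Numbering note: C1–C20 are the gibberellane positions of the target (C4 bears Me C18 and CO2H C19; C6 bears CO2H C7; C10 bears CO2H C20; C13 bears OH; C16=C17 is the methylene). In this numbering the target is (4R,5R,6S,8S,9R,10R,13S).

Assumption: the catalyst-controlled senses of induction in steps 1, 3 and 8 follow the usual models; if one is found reversed, the pseudoenantiomeric (step 1) or enantiomeric (steps 3, 8) catalyst is used.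

**Route**

Step 1
Reactants: 1 methyl 2-formylpropanoate; 2 methyl vinyl ketone
Product: 4 methyl (1R)-1-methyl-4-oxocyclohex-2-ene-1-carboxylate, via Michael adduct 3 (not isolated)
Conditions: 9-O-(9-phenanthryl)cupreidine (10 mol %), CH2Cl2, −24 °C; then pyrrolidine (0.3 equiv), AcOH (0.3 equiv), 40 °C
Reagents that add atoms: none
Why: Robinson annulation in which the bifunctional cinchona base delivers the enolised α-formyl ester (a 1,3-dicarbonyl Michael donor) to the enone and sets the C4 quaternary centre as (R), after which only the methyl-ketone enamine can condense onto the non-enolisable aldehyde to close ring A.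

Step 2
Reactants: 4 methyl (1R)-1-methyl-4-oxocyclohex-2-ene-1-carboxylate
Product: 5 methyl (1R)-3-iodo-1-methyl-4-oxocyclohex-2-ene-1-carboxylate
Conditions: I2 (1.5 equiv), pyridine/CH2Cl2 (1:1), 0 °C to rt
Reagents that add atoms: iodine, II
Why: Johnson α-iodination of an enone (pyridine conjugate addition, iodination of the enolate, elimination) places iodine on C10 and touches no stereocentre.

Step 3
Reactants: 5 methyl (1R)-3-iodo-1-methyl-4-oxocyclohex-2-ene-1-carboxylate
Product: 6 methyl (1R,4S)-4-hydroxy-3-iodo-1-methylcyclohex-2-ene-1-carboxylate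
Conditions: (R)-1-methyl-3,3-diphenyltetrahydro-1H,3H-pyrrolo[1,2-c][1,3,2]oxazaborole (0.2 equiv), BH3·SMe2 (0.7 equiv), THF, −20 °C; MeOH, then aqueous work-up
Reagents that add atoms: none
Why: Corey–Bakshi–Shibata reduction in which the in-plane iodoalkene is the large group, so the (R)-catalyst gives the (S)-carbinol at C1 with the hydroxyl cis to the C4 ester, as the next step requires.

Step 4
Reactants: 6 methyl (1R,4S)-4-hydroxy-3-iodo-1-methylcyclohex-2-ene-1-carboxylate; 7 trimethyl orthoacetate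
Product: 9 methyl (1R,2R)-3-iodo-2-(2-methoxy-2-oxoethyl)-1-methylcyclohex-3-ene-1-carboxylate, via mixed ketene acetal 8 (not isolated)
Conditions: 7 (8 equiv), EtCO2H (0.1 equiv), 140 °C, MeOH distilled off
Reagents that add atoms: none
Why: Johnson–Claisen rearrangement, suprafacial, so the acetate arm (C6, C7) is delivered to C5 on the face vacated by the C1 oxygen, that is cis to the C19 ester and trans to the C4 methyl, while the iodoalkene moves to C10=C1.

Step 5
Reactants: 10 cyclohexane-1,2-dione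
Product: 11 1,4-dioxaspiro[4.5]decan-6-one
Conditions: HOCH2CH2OH (1.05 equiv), p-toluenesulfonic acid (2 mol %), PhH, reflux (Dean–Stark)
Reagents that add atoms: ethane-1,2-diol, OCCO
Why: acid-catalysed monoketalisation with one equivalent of diol masks the future C13 carbonyl and leaves a ketone that can enolise on one side only, with no stereocentre formed.

Step 6
Reactants: 11 1,4-dioxaspiro[4.5]decan-6-one; 12 3-bromo-1-(trimethylsilyl)prop-1-yne
Product: 13 (7RS)-7-[3-(trimethylsilyl)prop-2-yn-1-yl]-1,4-dioxaspiro[4.5]decan-6-one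
Conditions: LiN(iPr)2 (1.1 equiv), THF, −78 °C; then 12, −78 to 0 °C
Reagents that add atoms: none
Why: enolate alkylation that can occur only at C8 because the other α-carbon is the ketal carbon, with a reactive propargylic bromide as SN2 partner; the racemic C8 centre is erased in step 7.

Step 7
Reactants: 13 (7RS)-7-[3-(trimethylsilyl)prop-2-yn-1-yl]-1,4-dioxaspiro[4.5]decan-6-one
Product: 14 7-[3-(trimethylsilyl)prop-2-yn-1-yl]-1,4-dioxaspiro[4.5]dec-7-en-6-one
Conditions: LiN(iPr)2 (1.2 equiv), THF, −78 to 0 °C; then PhS(Cl)=NtBu (1.3 equiv), −78 °C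
Reagents that add atoms: none
Why: Mukaiyama dehydrogenation of the lithium enolate (sulfenylation, then syn elimination through a five-membered transition state) gives the endocyclic 2-alkylcyclohexenone as it does for other 2-alkylcyclohexanones.

Step 8
Reactants: 14 7-[3-(trimethylsilyl)prop-2-yn-1-yl]-1,4-dioxaspiro[4.5]dec-7-en-6-one
Product: 15 (6R)-7-[3-(trimethylsilyl)prop-2-yn-1-yl]-1,4-dioxaspiro[4.5]dec-7-en-6-ol
Conditions: (R)-1-methyl-3,3-diphenyltetrahydro-1H,3H-pyrrolo[1,2-c][1,3,2]oxazaborole (0.2 equiv), BH3·SMe2 (0.7 equiv), toluene, −40 °C; MeOH, then aqueous work-up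
Reagents that add atoms: none
Why: Corey–Bakshi–Shibata reduction with the alkenyl side (in-plane CH2 substituent) as the large group gives the (R)-allylic alcohol, whose C14 oxygen marks the ring C face to which C10 is later delivered.

Step 9
Reactants: 9 methyl (1R,2R)-3-iodo-2-(2-methoxy-2-oxoethyl)-1-methylcyclohex-3-ene-1-carboxylate; 15 (6R)-7-[3-(trimethylsilyl)prop-2-yn-1-yl]-1,4-dioxaspiro[4.5]dec-7-en-6-ol; 16 carbon monoxide
Product: 17 (6R)-7-[3-(trimethylsilyl)prop-2-yn-1-yl]-1,4-dioxaspiro[4.5]dec-7-en-6-yl (5R,6R)-5-(methoxycarbonyl)-6-(2-methoxy-2-oxoethyl)-5-methylcyclohex-1-ene-1-carboxylate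
Conditions: PdCl2(PPh3)2 (5 mol %), CO (1 atm), Et3N (3 equiv), 4-(dimethylamino)pyridine (0.2 equiv), DMF, 60 °C
Reagents that add atoms: none
Why: palladium-catalysed alkoxycarbonylation (oxidative addition of the vinyl iodide, CO insertion, acyl transfer to the allylic alcohol relayed by the aminopyridine) forms the C10–C20 bond and the ester link in one operation without touching a stereocentre.

Step 10
Reactants: 17 (6R)-7-[3-(trimethylsilyl)prop-2-yn-1-yl]-1,4-dioxaspiro[4.5]dec-7-en-6-yl (5R,6R)-5-(methoxycarbonyl)-6-(2-methoxy-2-oxoethyl)-5-methylcyclohex-1-ene-1-carboxylate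
Product: 21 dimethyl (1R,2R,3R)-2-(2-methoxy-2-oxoethyl)-3-methyl-1-{(8R)-7-[3-(trimethylsilyl)prop-2-yn-1-yl]-1,4-dioxaspiro[4.5]dec-6-en-8-yl}cyclohexane-1,3-dicarboxylate, via silyl ketene acetal 18 (not isolated), via silyl ester 19 (not isolated), via carboxylic acid 20 (not isolated)
Conditions: [(Ph3P)CuH]6 (5 mol %), PhMe2SiH (1.5 equiv), toluene, 0 °C to rt, then 80 °C; then MeOH, Me3SiCHN2, 0 °C
Reagents that add atoms: (trimethylsilyl)diazomethane, C[Si](C)(C)C=[N+]=[N-]
Why: reductive Ireland–Claisen rearrangement in which CuH-catalysed 1,4-hydrosilylation makes the ring A silyl ketene acetal regiospecifically without base (the C6 methylene is untouched) and the [3,3] shift bonds C10 to C9 on the ring A face opposite the C5 side chain and C4 ester (C9 trans to C6) while transferring the C14 configuration suprafacially to C9, the acid then being methylated in the same flask.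

Step 11
Reactants: 21 dimethyl (1R,2R,3R)-2-(2-methoxy-2-oxoethyl)-3-methyl-1-{(8R)-7-[3-(trimethylsilyl)prop-2-yn-1-yl]-1,4-dioxaspiro[4.5]dec-6-en-8-yl}cyclohexane-1,3-dicarboxylate
Product: 22 dimethyl (1R,2R,3R)-2-(1-iodo-2-methoxy-2-oxoethyl)-3-methyl-1-{(8R)-7-[3-(trimethylsilyl)prop-2-yn-1-yl]-1,4-dioxaspiro[4.5]dec-6-en-8-yl}cyclohexane-1,3-dicarboxylate (both C6 epimers)
Conditions: LiN(iPr)2 (1.15 equiv), THF, −78 °C; then I2 (1.3 equiv), −78 °C
Reagents that add atoms: iodine, II
Why: ester enolate iodination at the only enolisable position (C4 and C10 are quaternary), the cold enolate reacting with iodine far faster than the trisubstituted alkene does, and the C6 epimer mixture being of no consequence because the radical of the next step is planar.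

Step 12
Reactants: 22 dimethyl (1R,2R,3R)-2-(1-iodo-2-methoxy-2-oxoethyl)-3-methyl-1-{(8R)-7-[3-(trimethylsilyl)prop-2-yn-1-yl]-1,4-dioxaspiro[4.5]dec-6-en-8-yl}cyclohexane-1,3-dicarboxylate (both C6 epimers)
Product: 23 trimethyl (4R,5R,6S,8S,9R,10R)-13,13-(ethylenedioxy)-17-(trimethylsilyl)-13,16-secogibberell-16-yne-7,19,20-trioate (ABC tricycle with the CH2C≡C–SiMe3 arm on quaternary C8)
Conditions: Bu3SnH (1.3 equiv, syringe pump, 6 h), azobisisobutyronitrile (0.2 equiv), PhH (5 mM), 80 °C
Reagents that add atoms: none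
Why: tin hydride-mediated 5-exo-trig radical cyclisation in which the electrophilic C6 α-ester radical adds to the proximal alkene carbon C8 (6-endo attack at C14 would need a bridged bicyclo[3.3.1] transition state), the three-atom tether from C9 enforces the cis B/C fusion so that C8 is set with the propargyl arm on the face of the C9 hydrogen, the C6 ester settles anti to the quaternary C4 branch on C5, and the C14 radical is reduced by Bu3SnH.

Step 13
Reactants: 23 trimethyl (4R,5R,6S,8S,9R,10R)-13,13-(ethylenedioxy)-17-(trimethylsilyl)-13,16-secogibberell-16-yne-7,19,20-trioate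
Product: 25 trimethyl (4R,5R,6S,8S,9R,10R)-13-oxo-13,16-secogibberell-16-yne-7,19,20-trioate (ABC tricycle with C13 ketone and prop-2-ynyl on C8), via terminal alkyne ketal 24 (not isolated)
Conditions: K2CO3 (0.3 equiv), MeOH, rt; then 1 M aq. HCl, THF, rt
Reagents that add atoms: water, O
Why: base methanolysis of the alkynylsilane followed by acid hydrolysis of the dioxolane, in that order so that no base meets the unmasked ketone whose β-carbon C8 carries the ester-bearing C6 (retro-Michael risk), with no stereocentre touched.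

Step 14
Reactants: 25 trimethyl (4R,5R,6S,8S,9R,10R)-13-oxo-13,16-secogibberell-16-yne-7,19,20-trioate
Product: 26 trimethyl (4R,5R,6S,8S,9R,10R,13S)-13-hydroxygibberell-16-ene-7,19,20-trioate (trimethyl ester of the target gibberellin)
Conditions: SmI2 (2.5 equiv), HMPA (8 equiv), t-BuOH (2 equiv), THF, 0 °C
Reagents that add atoms: none
Why: SmI2-mediated ketyl–alkyne reductive cyclisation in which the C13 ketyl radical adds 5-exo-dig to the propargyl alkyne, the vinyl radical is reduced and protonated to the exocyclic methylene, and the C13 carbinol configuration is fixed by the bicyclo[3.2.1]octane bridge.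

Step 15
Reactants: 26 trimethyl (4R,5R,6S,8S,9R,10R,13S)-13-hydroxygibberell-16-ene-7,19,20-trioate
Product: 27 (4R,5R,6S,8S,9R,10R,13S)-13-hydroxygibberell-16-ene-7,19,20-trioic acid (the target gibberellin)
Conditions: NaSEt (12 equiv), DMF, 100 °C; then 1 M aq. HCl
Reagents that add atoms: none
Why: thiolate SN2 demethylation at the O-methyl carbons cleaves all three esters, including the neopentyl-type C19 and C20 esters that resist saponification, and spares the tertiary allylic alcohol and the exocyclic alkene.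

**Compound list**

1 | methyl 2-formylpropanoate | COC(=O)C(C)C=O | starting material
2 | methyl vinyl ketone (but-3-en-2-one) | CC(=O)C=C | starting material
3 | methyl (2R)-2-formyl-2-methyl-5-oxohexanoate (not isolated) | COC(=O)[C@@](C)(C=O)CCC(C)=O | intermediate
4 | methyl (1R)-1-methyl-4-oxocyclohex-2-ene-1-carboxylate | COC(=O)[C@@]1(C)C=CC(=O)CC1 | intermediate
5 | methyl (1R)-3-iodo-1-methyl-4-oxocyclohex-2-ene-1-carboxylate | COC(=O)[C@@]1(C)C=C(I)C(=O)CC1 | intermediate
6 | methyl (1R,4S)-4-hydroxy-3-iodo-1-methylcyclohex-2-ene-1-carboxylate | COC(=O)[C@@]1(C)C=C(I)[C@@H](O)CC1 | intermediate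
7 | trimethyl orthoacetate (1,1,1-trimethoxyethane) | CC(OC)(OC)OC | starting material
8 | methyl (1R,4S)-3-iodo-4-[(1-methoxyethenyl)oxy]-1-methylcyclohex-2-ene-1-carboxylate (not isolated) | COC(=O)[C@@]1(C)C=C(I)[C@@H](OC(=C)OC)CC1 | intermediate
9 | methyl (1R,2R)-3-iodo-2-(2-methoxy-2-oxoethyl)-1-methylcyclohex-3-ene-1-carboxylate | IC1=CCC[C@@](C)(C(=O)OC)[C@H]1CC(=O)OC | intermediate
10 | cyclohexane-1,2-dione | O=C1CCCCC1=O | starting material
11 | 1,4-dioxaspiro[4.5]decan-6-one | O=C1CCCCC12OCCO2 | intermediate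
12 | 3-bromo-1-(trimethylsilyl)prop-1-yne | C[Si](C)(C)C#CCBr | starting material
13 | (7RS)-7-[3-(trimethylsilyl)prop-2-yn-1-yl]-1,4-dioxaspiro[4.5]decan-6-one | O=C1C(CC#C[Si](C)(C)C)CCCC12OCCO2 | intermediate
14 | 7-[3-(trimethylsilyl)prop-2-yn-1-yl]-1,4-dioxaspiro[4.5]dec-7-en-6-one | O=C1C(CC#C[Si](C)(C)C)=CCCC12OCCO2 | intermediate
15 | (6R)-7-[3-(trimethylsilyl)prop-2-yn-1-yl]-1,4-dioxaspiro[4.5]dec-7-en-6-ol | O[C@@H]1C(CC#C[Si](C)(C)C)=CCCC12OCCO2 | intermediate
16 | carbon monoxide | [C-]#[O+] | starting material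
17 | (6R)-7-[3-(trimethylsilyl)prop-2-yn-1-yl]-1,4-dioxaspiro[4.5]dec-7-en-6-yl (5R,6R)-5-(methoxycarbonyl)-6-(2-methoxy-2-oxoethyl)-5-methylcyclohex-1-ene-1-carboxylate | O=C(O[C@@H]1C(CC#C[Si](C)(C)C)=CCCC12OCCO2)C1=CCC[C@@](C)(C(=O)OC)[C@H]1CC(=O)OC | intermediate
18 | O-dimethylphenylsilyl O-(ring C allyl) ketene acetal at C10=C20 of the ring A diester (not isolated) | C[Si](C)(c1ccccc1)OC(O[C@@H]1C(CC#C[Si](C)(C)C)=CCCC12OCCO2)=C1CCC[C@@](C)(C(=O)OC)[C@H]1CC(=O)OC | intermediate
19 | dimethylphenylsilyl ester of acid 20 (not isolated) | C[Si](C)(C)C#CCC1=CC2(OCCO2)CC[C@H]1[C@]1(C(=O)O[Si](C)(C)c2ccccc2)CCC[C@@](C)(C(=O)OC)[C@H]1CC(=O)OC | intermediate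
20 | (1R,2R,3R)-3-(methoxycarbonyl)-2-(2-methoxy-2-oxoethyl)-3-methyl-1-{(8R)-7-[3-(trimethylsilyl)prop-2-yn-1-yl]-1,4-dioxaspiro[4.5]dec-6-en-8-yl}cyclohexane-1-carboxylic acid (not isolated) | C[Si](C)(C)C#CCC1=CC2(OCCO2)CC[C@H]1[C@]1(C(=O)O)CCC[C@@](C)(C(=O)OC)[C@H]1CC(=O)OC | intermediate
21 | dimethyl (1R,2R,3R)-2-(2-methoxy-2-oxoethyl)-3-methyl-1-{(8R)-7-[3-(trimethylsilyl)prop-2-yn-1-yl]-1,4-dioxaspiro[4.5]dec-6-en-8-yl}cyclohexane-1,3-dicarboxylate | C[Si](C)(C)C#CCC1=CC2(OCCO2)CC[C@H]1[C@]1(C(=O)OC)CCC[C@@](C)(C(=O)OC)[C@H]1CC(=O)OC | intermediate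
22 | dimethyl (1R,2R,3R)-2-(1-iodo-2-methoxy-2-oxoethyl)-3-methyl-1-{(8R)-7-[3-(trimethylsilyl)prop-2-yn-1-yl]-1,4-dioxaspiro[4.5]dec-6-en-8-yl}cyclohexane-1,3-dicarboxylate, both C6 epimers | C[Si](C)(C)C#CCC1=CC2(OCCO2)CC[C@H]1[C@]1(C(=O)OC)CCC[C@@](C)(C(=O)OC)[C@H]1C(I)C(=O)OC | intermediate
23 | trimethyl (4R,5R,6S,8S,9R,10R)-13,13-(ethylenedioxy)-17-(trimethylsilyl)-13,16-secogibberell-16-yne-7,19,20-trioate (gibberellane numbering; ABC tricycle, C13 ethylene ketal, CH2C≡C–SiMe3 on C8) | C[Si](C)(C)C#CC[C@]23CC4(OCCO4)CC[C@H]2[C@]1(C(=O)OC)CCC[C@@](C)(C(=O)OC)[C@H]1[C@@H]3C(=O)OC | intermediate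
24 | trimethyl (4R,5R,6S,8S,9R,10R)-13,13-(ethylenedioxy)-13,16-secogibberell-16-yne-7,19,20-trioate (as 23 with a terminal alkyne, ketal intact; not isolated) | C#CC[C@]23CC4(OCCO4)CC[C@H]2[C@]1(C(=O)OC)CCC[C@@](C)(C(=O)OC)[C@H]1[C@@H]3C(=O)OC | intermediate
25 | trimethyl (4R,5R,6S,8S,9R,10R)-13-oxo-13,16-secogibberell-16-yne-7,19,20-trioate (ABC tricycle, C13 ketone, prop-2-ynyl on C8) | C#CC[C@]23CC(=O)CC[C@H]2[C@]1(C(=O)OC)CCC[C@@](C)(C(=O)OC)[C@H]1[C@@H]3C(=O)OC | intermediate
26 | trimethyl (4R,5R,6S,8S,9R,10R,13S)-13-hydroxygibberell-16-ene-7,19,20-trioate (trimethyl ester of the target gibberellin) | C=C1C[C@]23C[C@@]1(O)CC[C@H]2[C@]1(C(=O)OC)CCC[C@@](C)(C(=O)OC)[C@H]1[C@@H]3C(=O)OC | intermediate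
27 | (4R,5R,6S,8S,9R,10R,13S)-13-hydroxygibberell-16-ene-7,19,20-trioic acid (the target gibberellin) | C=C1C[C@]23C[C@@]1(O)CC[C@H]2[C@]1(C(=O)O)CCC[C@@](C)(C(=O)O)[C@H]1[C@@H]3C(=O)O | target

**Count and risks**

Total step count: 15. Longest linear sequence: 11 steps (steps 1–4 then 9–15; the ring C branch, steps 5–8 then 9–15, is equally long).

The three steps most likely to fail:

Step 12 (radical closure of ring B at a quaternary carbon). The radical may be reduced before it cyclises, or the cyclisation may be slow at the hindered C8. The fallback closes the same bond by enolate chemistry. It sets out from 21: pyridinium p-toluenesulfonate in wet acetone unmasks the ketone as the conjugated cyclohexenone triester F1. KOt-Bu (0.3 equiv) in THF/t-BuOH at 0 °C then effects intramolecular Michael addition of the C6 ester enolate to the enone β-carbon C8, giving the silylalkyne keto triester F2 with the same tether-controlled cis B/C fusion and the thermodynamic C6 configuration. Bu4NF buffered with AcOH removes the silyl group, and the route is rejoined at 25.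

Step 10 (reductive Ireland–Claisen). The hindered cyclic enoate may resist CuH, or the [3,3] shift that forms the vicinal quaternary and tertiary centres may be slow or poorly face-selective. The fallback forms C9–C10 by an intermolecular allylic alkylation. It sets out from 9 and 15: 9 is methoxycarbonylated (PdCl2(PPh3)2, CO, MeOH, Et3N) to the ring A enoate triester F3, a less hindered substrate that [(Ph3P)CuH]6/PhMe2SiH converts into the silyl ketene acetal F4. Alcohol 15 is acylated (ClCO2Me, pyridine) to the allylic methyl carbonate F5. Pd2(dba)3/dppe in THF at 40 °C then joins F4 and F5 in a Tsuji–Trost allylation: attack is at the less hindered allyl terminus C9, with net retention so that C10 arrives on the face the carbonate oxygen occupied, and anti to the C5 side chain on ring A. The route is rejoined at 21.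

Step 9 (carbonylative esterification). The hindered secondary allylic alcohol may intercept the acyl-palladium slowly, and the allylic ester product can be ionised by zerovalent palladium. The fallback separates the two events. It sets out from 9: hydroxycarbonylation (Pd(OAc)2, dppf, CO, KOAc, DMSO/H2O) gives the cyclohexenecarboxylic acid F6, which is esterified with 15 under Yamaguchi conditions (2,4,6-trichlorobenzoyl chloride, Et3N, then 4-(dimethylamino)pyridine, toluene), so the allylic ester never meets zerovalent palladium. The route is rejoined at 17.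

Further compounds
F1 | step 12 | dimethyl (1R,2R,3R)-2-(2-methoxy-2-oxoethyl)-3-methyl-1-{(1R)-4-oxo-2-[3-(trimethylsilyl)prop-2-yn-1-yl]cyclohex-2-en-1-yl}cyclohexane-1,3-dicarboxylate | C[Si](C)(C)C#CCC1=CC(=O)CC[C@H]1[C@]1(C(=O)OC)CCC[C@@](C)(C(=O)OC)[C@H]1CC(=O)OC
F2 | step 12 | trimethyl (4R,5R,6S,8S,9R,10R)-13-oxo-17-(trimethylsilyl)-13,16-secogibberell-16-yne-7,19,20-trioate (as 25 but silylated) | C[Si](C)(C)C#CC[C@]23CC(=O)CC[C@H]2[C@]1(C(=O)OC)CCC[C@@](C)(C(=O)OC)[C@H]1[C@@H]3C(=O)OC
F3 | step 10 | dimethyl (1R,2R)-2-(2-methoxy-2-oxoethyl)-1-methylcyclohex-3-ene-1,3-dicarboxylate | COC(=O)C1=CCC[C@@](C)(C(=O)OC)[C@H]1CC(=O)OC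
F4 | step 10 | methyl (1R,2S)-3-{[dimethyl(phenyl)silyl]oxy(methoxy)methylidene}-2-(2-methoxy-2-oxoethyl)-1-methylcyclohexane-1-carboxylate | COC(O[Si](C)(C)c1ccccc1)=C1CCC[C@@](C)(C(=O)OC)[C@H]1CC(=O)OC
F5 | step 10 | methyl (6R)-7-[3-(trimethylsilyl)prop-2-yn-1-yl]-1,4-dioxaspiro[4.5]dec-7-en-6-yl carbonate | COC(=O)O[C@@H]1C(CC#C[Si](C)(C)C)=CCCC12OCCO2
F6 | step 9 | (5R,6R)-5-(methoxycarbonyl)-6-(2-methoxy-2-oxoethyl)-5-methylcyclohex-1-ene-1-carboxylic acid | OC(=O)C1=CCC[C@@](C)(C(=O)OC)[C@H]1CC(=O)OC
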